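**Plan**

1. Tetralin numbering is used throughout, also for the matching carbons of open-chain intermediates; ring A is the fused benzene ring, ring B the carbocycle, ring C the pendant aryl group. The first cut is the C4–C4a bond of ring B: C3 carries two one-carbon arms, the ring CH2 (C4) and the CH2OH carbon, which are the two CH2 groups of a 3-substituted oxetane, and C4a lies para to the C7 hydroxyl of ring A.
2. The oxetane goes back to a malonate; the C2–C3 bond is then cut to an aldehyde enamine plus bromomalonate, and the C1–ring C bond to an enal plus an arylboronic acid.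
3. Forward: isovanillin → enal 3 → diarylpropanal 5 (C1–ring C bond) → malonate 7 (C2–C3 bond) → diol 10 → oxetane 12 → protecting-group exchange → ring B closed as the last skeletal bond (15 → 16) → release of the ring C phenol.
4. Stereochemistry: C1 from a chiral diene–rhodium catalyst, C2 from an imidazolidinone organocatalyst, C3 from the C1/C2 centres in the chair-like ring closure, which chooses between the two oxetane CH2 groups.
5. The ring closure also frees the C3 hydroxymethyl group while the C2 arm already carries its acetate, so the two primary alcohols never have to be told apart afterwards.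

Key step: step 12

Remark: the antipode of the diene ligand in step 3 is assumed to be the one that arylates the Re face of C3 of enal 3; if the sense on this enal is the opposite, the other antipode is used.

**Route**

Step 1
Reactants: 1 isovanillin (3-hydroxy-4-methoxybenzaldehyde)
Product: 2 4-methoxy-3-[(triisopropylsilyl)oxy]benzaldehyde
Conditions: TIPSCl (1.1 equiv), imidazole (2.2 equiv), DMF, 23 °C
Reagents that add atoms: triisopropylsilyl chloride, CC(C)[Si](Cl)(C(C)C)C(C)C
Why: Silyl ether formation on the phenol, with TIPS chosen because it should survive aqueous base, hydride, alkyllithium and hydrogenolysis and is the only group later removed by fluoride, which singles out the ring A phenol.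

Step 2
Reactants: 2 4-methoxy-3-[(triisopropylsilyl)oxy]benzaldehyde
Product: 3 (E)-3-{4-methoxy-3-[(triisopropylsilyl)oxy]phenyl}prop-2-enal
Conditions: Ph3P=CHCHO (1.2 equiv), toluene, 80 °C
Reagents that add atoms: (triphenylphosphoranylidene)acetaldehyde, O=CC=P(c1ccccc1)(c1ccccc1)c1ccccc1
Why: Wittig reaction with the stabilised formyl ylide should give the E-cinnamaldehyde by two-carbon homologation.

Step 3
Reactants: 3 (E)-enal; 4 [4-(benzyloxy)-3-methoxyphenyl]boronic acid (1.5 equiv)
Product: 5 (3S)-3-[4-(benzyloxy)-3-methoxyphenyl]-3-{4-methoxy-3-[(triisopropylsilyl)oxy]phenyl}propanal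
Conditions: [RhCl(C2H4)2]2 (2.5 mol%), Ph-bod* chiral diene (2,5-diphenylbicyclo[2.2.2]octa-2,5-diene, 5.5 mol%, antipode as in the remark), KOH (20 mol%), dioxane/H2O 10:1, 30 °C
Reagents that add atoms: none
Why: Rhodium-catalysed asymmetric 1,4-addition of an arylboronic acid to an enal (Hayashi–Miyaura reaction) on a chiral diene complex, which suppresses 1,2-addition, should transfer the aryl group to the Re face of the β-carbon and so set the diarylmethine centre (future C1) under ligand control.

Step 4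
Reactants: 5 (3S)-diarylpropanal; 6 diethyl bromomalonate (1.3 equiv)
Product: 7 diethyl 2-[(2R,3S)-3-[4-(benzyloxy)-3-methoxyphenyl]-3-{4-methoxy-3-[(triisopropylsilyl)oxy]phenyl}-1-oxopropan-2-yl]propanedioate
Conditions: (2R,5S)-2-tert-butyl-3,5-dimethylimidazolidin-4-one·TfOH (20 mol%), Ru(bpy)3Cl2 (0.5 mol%), 2,6-lutidine (2 equiv), DMF, visible light, 23 °C
Reagents that add atoms: none
Why: Photoredox organocatalytic enantioselective α-alkylation of an aldehyde, in which the malonyl radical formed by one-electron reduction of 6 should add to the Si face of the E-enamine while the catalyst shields the Re face, sets the future C2 centre under catalyst control by analogy with linear and β-branched aldehydes.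

Step 5
Reactants: 7 aldehyde malonate
Product: 8 diethyl 2-[(2R,3S)-3-[4-(benzyloxy)-3-methoxyphenyl]-1-hydroxy-3-{4-methoxy-3-[(triisopropylsilyl)oxy]phenyl}propan-2-yl]propanedioate
Conditions: NaBH4 (1.0 equiv), EtOH/CH2Cl2 1:1, −40 °C; AcOH quench at −40 °C; used crude
Reagents that add atoms: none
Why: Chemoselective borohydride reduction of the aldehyde beside the malonate esters, run cold and quenched with acid so that the γ-hydroxy diester should not lactonise and the α-centre should not epimerise.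

Step 6
Reactants: 8 hydroxy malonate
Product: 9 diethyl 2-[(2R,3S)-1-(benzyloxy)-3-[4-(benzyloxy)-3-methoxyphenyl]-3-{4-methoxy-3-[(triisopropylsilyl)oxy]phenyl}propan-2-yl]propanedioate
Conditions: BnOC(=NH)CCl3 (1.5 equiv), TfOH (5 mol%), CH2Cl2/cyclohexane 1:2, 0 °C
Reagents that add atoms: benzyl 2,2,2-trichloroacetimidate, N=C(OCc1ccccc1)C(Cl)(Cl)Cl
Why: Acid-catalysed O-benzylation with a trichloroacetimidate is chosen because basic benzylation would deprotonate the malonate and drive lactonisation, and the benzyl ether keeps the C2 arm distinct from the two malonate-derived arms.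

Step 7
Reactants: 9 benzyl ether malonate
Product: 10 2-[(2R,3S)-1-(benzyloxy)-3-[4-(benzyloxy)-3-methoxyphenyl]-3-{4-methoxy-3-[(triisopropylsilyl)oxy]phenyl}propan-2-yl]propane-1,3-diol
Conditions: LiAlH4 (3 equiv), THF, 0 → 23 °C; Rochelle salt work-up
Reagents that add atoms: none
Why: Hydride reduction of the malonate should give the 2-substituted propane-1,3-diol whose two CH2OH groups are the later C4 and C3–CH2OH, with benzyl and aryl TIPS ethers inert.

Step 8
Reactants: 10 1,3-diol
Product: 12 3-[(2R,3S)-1-(benzyloxy)-3-[4-(benzyloxy)-3-methoxyphenyl]-3-{4-methoxy-3-[(triisopropylsilyl)oxy]phenyl}propan-2-yl]oxetane, via monotosylate 11 (not isolated)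
Conditions: n-BuLi (1.0 equiv), THF, 0 °C; TsCl (1.0 equiv), 0 °C; n-BuLi (1.05 equiv), 0 → 60 °C
Reagents that add atoms: p-toluenesulfonyl chloride, Cc1ccc(cc1)S(=O)(=O)Cl (tosyl group carried by 11 only)
Why: One-pot monotosylation of the lithium alkoxide followed by intramolecular Williamson etherification (4-exo-tet) of the second alkoxide should give the 3-substituted oxetane, and no stereocentre arises because both diastereomers of 11 close to the same oxetane.

Step 9
Reactants: 12 oxetane
Product: 13 4-[(1S,2R)-3-hydroxy-1-{4-methoxy-3-[(triisopropylsilyl)oxy]phenyl}-2-(oxetan-3-yl)propyl]-2-methoxyphenol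
Conditions: H2 (1 atm), 10% Pd/C, EtOAc/EtOH 1:1, 23 °C
Reagents that add atoms: none
Why: Neutral hydrogenolysis should remove the aryl and the alkyl benzyl ether while leaving the oxetane and the aryl TIPS ether untouched.

Step 10
Reactants: 13 phenol alcohol
Product: 14 (2R,3S)-3-[4-(acetyloxy)-3-methoxyphenyl]-3-{4-methoxy-3-[(triisopropylsilyl)oxy]phenyl}-2-(oxetan-3-yl)propyl acetate
Conditions: Ac2O (3 equiv), pyridine (6 equiv), DMAP (5 mol%), CH2Cl2, 0 → 23 °C
Reagents that add atoms: acetic anhydride, CC(=O)OC(C)=O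
Why: DMAP-catalysed acylation installs the primary acetate of the target and at the same time acetylates the ring C phenol, which deactivates ring C for the ring closure.

Step 11
Reactants: 14 diacetate
Product: 15 (2R,3R)-3-[4-(acetyloxy)-3-methoxyphenyl]-3-(3-hydroxy-4-methoxyphenyl)-2-(oxetan-3-yl)propyl acetate
Conditions: TBAF (1.1 equiv), AcOH (1.2 equiv), THF, 0 °C
Reagents that add atoms: none
Why: Fluoride-induced cleavage of the aryl silyl ether, buffered with acetic acid so that the phenoxide cannot attack the acetates, frees only the ring A phenol (the descriptor at the diarylmethine carbon changes by priority only).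

Step 12
Reactants: 15 oxetane phenol
Product: 16 [(1S,2R,3R)-1-[4-(acetyloxy)-3-methoxyphenyl]-7-hydroxy-3-(hydroxymethyl)-6-methoxy-1,2,3,4-tetrahydronaphthalen-2-yl]methyl acetate
Conditions: Sc(OTf)3 (10 mol%), 1,2-dichloroethane (0.01 M), 0 → 40 °C
Reagents that add atoms: none
Why: Sc(OTf)3 binds the oxetane oxygen and C4a of ring A, the carbon para to the free C7 hydroxyl, attacks one of the two diastereotopic oxetane CH2 groups from the backside (SN2-like Friedel–Crafts alkylation), after which the arenium ion loses a proton and the former oxetane oxygen ends as the free C3 hydroxymethyl group. The closest known reaction types are the Lewis acid-promoted Friedel–Crafts alkylation of arenes by oxetanes, the acid-catalysed opening of 3-substituted oxetanes by a nucleophile tethered at C3, and the epoxy-arene cyclisation. Ring B closes in the 6-exo-tet mode through a chair-like transition state in which backside attack places the untouched CH2–O arm anti-periplanar to the forming C4–C4a bond, which is the equatorial position on C3. The new C3 centre is therefore controlled by the C1 and C2 centres: only attack on the CH2 group that keeps the C1 aryl and the C2 acetoxymethyl group equatorial as well should be low in energy, and this gives the all-trans ring. The step needs selectivity between the two aryl rings, between the para and ortho carbons of ring A and between the two CH2 groups; the substrate secures the first by the acetate on ring C (meta to the only ring C carbons that could close the same ring) against the free para hydroxyl on ring A, the second by the crowding of the ortho carbon between hydroxyl and side chain, and the third by the chair argument above. Because the C2 arm already carries its acetate, the alcohol that is set free is the only free primary alcohol and no later differentiation is needed.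

Step 13
Reactants: 16 tetralin aryl acetate
Product: 17 [(1S,2R,3R)-7-hydroxy-1-(4-hydroxy-3-methoxyphenyl)-3-(hydroxymethyl)-6-methoxy-1,2,3,4-tetrahydronaphthalen-2-yl]methyl acetate (target)
Conditions: NH4OAc (10 equiv), MeOH/H2O 4:1, 23 °C
Reagents that add atoms: none
Why: Chemoselective solvolysis of the phenolic acetate under neutral ammonium acetate conditions should be much faster than that of the primary alkyl acetate and touches no stereocentre.

**Compound list**

1 | isovanillin (3-hydroxy-4-methoxybenzaldehyde) | COc1ccc(C=O)cc1O | starting material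
2 | 4-methoxy-3-[(triisopropylsilyl)oxy]benzaldehyde | COc1ccc(C=O)cc1O[Si](C(C)C)(C(C)C)C(C)C | intermediate
3 | (E)-3-{4-methoxy-3-[(triisopropylsilyl)oxy]phenyl}prop-2-enal | COc1ccc(/C=C/C=O)cc1O[Si](C(C)C)(C(C)C)C(C)C | intermediate
4 | [4-(benzyloxy)-3-methoxyphenyl]boronic acid | COc1cc(B(O)O)ccc1OCc1ccccc1 | starting material
5 | (3S)-3-[4-(benzyloxy)-3-methoxyphenyl]-3-{4-methoxy-3-[(triisopropylsilyl)oxy]phenyl}propanal | COc1cc([C@@H](c2cc(O[Si](C(C)C)(C(C)C)C(C)C)c(OC)cc2)CC=O)ccc1OCc1ccccc1 | intermediate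
6 | diethyl bromomalonate (diethyl 2-bromopropanedioate) | CCOC(=O)C(Br)C(=O)OCC | starting material
7 | diethyl 2-[(2R,3S)-3-[4-(benzyloxy)-3-methoxyphenyl]-3-{4-methoxy-3-[(triisopropylsilyl)oxy]phenyl}-1-oxopropan-2-yl]propanedioate | COc1cc([C@@H](c2cc(O[Si](C(C)C)(C(C)C)C(C)C)c(OC)cc2)[C@@H](C=O)C(C(=O)OCC)C(=O)OCC)ccc1OCc1ccccc1 | intermediate
8 | diethyl 2-[(2R,3S)-3-[4-(benzyloxy)-3-methoxyphenyl]-1-hydroxy-3-{4-methoxy-3-[(triisopropylsilyl)oxy]phenyl}propan-2-yl]propanedioate | COc1cc([C@@H](c2cc(O[Si](C(C)C)(C(C)C)C(C)C)c(OC)cc2)[C@@H](CO)C(C(=O)OCC)C(=O)OCC)ccc1OCc1ccccc1 | intermediate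
9 | diethyl 2-[(2R,3S)-1-(benzyloxy)-3-[4-(benzyloxy)-3-methoxyphenyl]-3-{4-methoxy-3-[(triisopropylsilyl)oxy]phenyl}propan-2-yl]propanedioate | COc1cc([C@@H](c2cc(O[Si](C(C)C)(C(C)C)C(C)C)c(OC)cc2)[C@@H](COCc2ccccc2)C(C(=O)OCC)C(=O)OCC)ccc1OCc1ccccc1 | intermediate
10 | 2-[(2R,3S)-1-(benzyloxy)-3-[4-(benzyloxy)-3-methoxyphenyl]-3-{4-methoxy-3-[(triisopropylsilyl)oxy]phenyl}propan-2-yl]propane-1,3-diol | COc1cc([C@@H](c2cc(O[Si](C(C)C)(C(C)C)C(C)C)c(OC)cc2)[C@@H](COCc2ccccc2)C(CO)CO)ccc1OCc1ccccc1 | intermediate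
11 | mono-p-toluenesulfonate of diol 10 (either CH2OH group, both diastereomers) | COc1cc([C@@H](c2cc(O[Si](C(C)C)(C(C)C)C(C)C)c(OC)cc2)[C@@H](COCc2ccccc2)C(CO)COS(=O)(=O)c2ccc(C)cc2)ccc1OCc1ccccc1 | intermediate
12 | 3-[(2R,3S)-1-(benzyloxy)-3-[4-(benzyloxy)-3-methoxyphenyl]-3-{4-methoxy-3-[(triisopropylsilyl)oxy]phenyl}propan-2-yl]oxetane | COc1cc([C@@H](c2cc(O[Si](C(C)C)(C(C)C)C(C)C)c(OC)cc2)[C@@H](COCc2ccccc2)C2COC2)ccc1OCc1ccccc1 | intermediate
13 | 4-[(1S,2R)-3-hydroxy-1-{4-methoxy-3-[(triisopropylsilyl)oxy]phenyl}-2-(oxetan-3-yl)propyl]-2-methoxyphenol | COc1cc([C@@H](c2cc(O[Si](C(C)C)(C(C)C)C(C)C)c(OC)cc2)[C@@H](CO)C2COC2)ccc1O | intermediate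
14 | (2R,3S)-3-[4-(acetyloxy)-3-methoxyphenyl]-3-{4-methoxy-3-[(triisopropylsilyl)oxy]phenyl}-2-(oxetan-3-yl)propyl acetate | COc1cc([C@@H](c2cc(O[Si](C(C)C)(C(C)C)C(C)C)c(OC)cc2)[C@@H](COC(C)=O)C2COC2)ccc1OC(C)=O | intermediate
15 | (2R,3R)-3-[4-(acetyloxy)-3-methoxyphenyl]-3-(3-hydroxy-4-methoxyphenyl)-2-(oxetan-3-yl)propyl acetate | COc1cc([C@@H](c2cc(O)c(OC)cc2)[C@@H](COC(C)=O)C2COC2)ccc1OC(C)=O | intermediate
16 | [(1S,2R,3R)-1-[4-(acetyloxy)-3-methoxyphenyl]-7-hydroxy-3-(hydroxymethyl)-6-methoxy-1,2,3,4-tetrahydronaphthalen-2-yl]methyl acetate | COc1cc([C@H]2c3cc(O)c(OC)cc3C[C@@H](CO)[C@@H]2COC(C)=O)ccc1OC(C)=O | intermediate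
17 | [(1S,2R,3R)-7-hydroxy-1-(4-hydroxy-3-methoxyphenyl)-3-(hydroxymethyl)-6-methoxy-1,2,3,4-tetrahydronaphthalen-2-yl]methyl acetate | COc1cc([C@H]2c3cc(O)c(OC)cc3C[C@@H](CO)[C@@H]2COC(C)=O)ccc1O | target

**Step count**

Total: 13 steps. Longest linear sequence: 13 steps (from isovanillin; 4 and 6 are purchased).

**Steps most likely to fail**

Step 12 (ring closure). What may go wrong is closure through the wrong nucleophilic carbon (the ring A carbon ortho to the hydroxyl, or a ring C carbon), capture of the activated oxetane by the neighbouring acetate carbonyl or by a second molecule, or poor discrimination of the two CH2 groups. The fallback replaces the cationic oxetane opening by an anionic phenoxide C-alkylation on a cyclic sulfate, with no acid and no acetate present. It sets out from diol 10 and comes back at 16.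
- Diol 10 is treated with SOCl2 and Et3N (CH2Cl2, 0 °C) to give the cyclic sulfite F1, which is oxidised (RuCl3 cat., NaIO4, MeCN/CCl4/H2O, 0 °C) to the six-membered cyclic sulfate F2.
- TBAF in THF removes the TIPS group, and the ring A phenoxide so formed, the only nucleophilic arene since ring C is a benzyl ether, should alkylate itself at its para carbon on one sulfate CH2 (6-exo-tet, same chair argument) to give the tetrabutylammonium sulfate monoester F3.
- Catalytic H2SO4 in wet THF hydrolyses F3 to the tetralin phenol alcohol F4.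
- Silylation (TBSCl, imidazole, DMF) gives the bis-silyl ether F5, hydrogenolysis (H2, Pd/C) the phenol alcohol F6, and acetylation (Ac2O, pyridine, DMAP) the diacetate F7.
- Buffered fluoride (TBAF/AcOH, THF) removes both TBS groups and returns 16.

Step 5 (with its follow-up benzylation). What may go wrong is lactonisation of the γ-hydroxy malonate during the reduction or under the acid of the benzylation, which would erase the distinction between the C2 arm and the malonate arms. The fallback differentiates the arms after full reduction instead. It sets out from aldehyde 7 and comes back at diol 10.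
- LiAlH4 (THF, 0 °C) reduces 7 completely to the triol F8.
- 2,2-Dimethoxypropane with PPTS closes the six-membered acetonide across the 1,3-diol, which is favoured over the seven-membered alternative, to give the acetonide alcohol F9.
- The remaining primary alcohol is benzylated (NaH, BnBr, Bu4NI, THF, 0 → 23 °C) to the benzyl ether acetonide F10.
- Aqueous acetic acid (23 °C) removes the acetonide and returns 10.

Step 13 (phenol release). What may go wrong is acyl transfer from the C2 acetoxymethyl group to the neighbouring free hydroxymethyl group, or partial loss of the alkyl acetate, during solvolysis of the aryl acetate. The fallback uses a deactivating group on ring C that leaves by neutral hydrogenolysis. It sets out from 13 and comes back at 17.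
- The ring C phenol of 13 is converted selectively (CbzCl, K2CO3, acetone, 0 °C; the phenoxide reacts, the primary alcohol should not) into the aryl benzyl carbonate F11.
- The alcohol is acetylated (Ac2O, pyridine, DMAP) to the carbonate acetate F12.
- TBAF/AcOH frees the ring A phenol to give the oxetane phenol F13.
- The Sc(OTf)3 ring closure of step 12 gives the tetralin carbonate F14.
- Hydrogenolysis (H2, Pd/C, EtOAc) removes the carbonate as toluene and carbon dioxide and gives 17 without any solvolytic step after the ring closure.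

Further compounds
F1 | step 12 | 5-[(2R,3S)-1-(benzyloxy)-3-[4-(benzyloxy)-3-methoxyphenyl]-3-{4-methoxy-3-[(triisopropylsilyl)oxy]phenyl}propan-2-yl]-1,3,2-dioxathiane 2-oxide (cyclic sulfite of 10) | COc1cc([C@@H](c2cc(O[Si](C(C)C)(C(C)C)C(C)C)c(OC)cc2)[C@@H](COCc2ccccc2)C2COS(=O)OC2)ccc1OCc1ccccc1
F2 | step 12 | 5-[(2R,3S)-1-(benzyloxy)-3-[4-(benzyloxy)-3-methoxyphenyl]-3-{4-methoxy-3-[(triisopropylsilyl)oxy]phenyl}propan-2-yl]-1,3,2-dioxathiane 2,2-dioxide (cyclic sulfate of 10) | COc1cc([C@@H](c2cc(O[Si](C(C)C)(C(C)C)C(C)C)c(OC)cc2)[C@@H](COCc2ccccc2)C2COS(=O)(=O)OC2)ccc1OCc1ccccc1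
F3 | step 12 | tetrabutylammonium [(2R,3R,4S)-3-[(benzyloxy)methyl]-4-[4-(benzyloxy)-3-methoxyphenyl]-6-hydroxy-7-methoxy-1,2,3,4-tetrahydronaphthalen-2-yl]methyl sulfate | CCCC[N+](CCCC)(CCCC)CCCC.COc1cc([C@H]2c3cc(O)c(OC)cc3C[C@@H](COS(=O)(=O)[O-])[C@@H]2COCc2ccccc2)ccc1OCc1ccccc1
F4 | step 12 | (6R,7R,8S)-7-[(benzyloxy)methyl]-8-[4-(benzyloxy)-3-methoxyphenyl]-6-(hydroxymethyl)-3-methoxy-5,6,7,8-tetrahydronaphthalen-2-ol | COc1cc([C@H]2c3cc(O)c(OC)cc3C[C@@H](CO)[C@@H]2COCc2ccccc2)ccc1OCc1ccccc1
F5 | step 12 | bis(tert-butyldimethylsilyl) ether of F4 (phenol and primary alcohol silylated; 6R,7R,8S) | COc1cc([C@H]2c3cc(O[Si](C)(C)C(C)(C)C)c(OC)cc3C[C@@H](CO[Si](C)(C)C(C)(C)C)[C@@H]2COCc2ccccc2)ccc1OCc1ccccc1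
F6 | step 12 | 4-[(1S,2R,3R)-7-[(tert-butyldimethylsilyl)oxy]-3-{[(tert-butyldimethylsilyl)oxy]methyl}-2-(hydroxymethyl)-6-methoxy-1,2,3,4-tetrahydronaphthalen-1-yl]-2-methoxyphenol | COc1cc([C@H]2c3cc(O[Si](C)(C)C(C)(C)C)c(OC)cc3C[C@@H](CO[Si](C)(C)C(C)(C)C)[C@@H]2CO)ccc1O
F7 | step 12 | [(1S,2R,3R)-1-[4-(acetyloxy)-3-methoxyphenyl]-7-[(tert-butyldimethylsilyl)oxy]-3-{[(tert-butyldimethylsilyl)oxy]methyl}-6-methoxy-1,2,3,4-tetrahydronaphthalen-2-yl]methyl acetate | COc1cc([C@H]2c3cc(O[Si](C)(C)C(C)(C)C)c(OC)cc3C[C@@H](CO[Si](C)(C)C(C)(C)C)[C@@H]2COC(C)=O)ccc1OC(C)=O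
F8 | step 5 | (3R)-3-{(S)-[4-(benzyloxy)-3-methoxyphenyl]{4-methoxy-3-[(triisopropylsilyl)oxy]phenyl}methyl}-2-(hydroxymethyl)butane-1,4-diol | COc1cc([C@@H](c2cc(O[Si](C(C)C)(C(C)C)C(C)C)c(OC)cc2)[C@@H](CO)C(CO)CO)ccc1OCc1ccccc1
F9 | step 5 | (2R,3S)-3-[4-(benzyloxy)-3-methoxyphenyl]-2-(2,2-dimethyl-1,3-dioxan-5-yl)-3-{4-methoxy-3-[(triisopropylsilyl)oxy]phenyl}propan-1-ol | COc1cc([C@@H](c2cc(O[Si](C(C)C)(C(C)C)C(C)C)c(OC)cc2)[C@@H](CO)C2COC(C)(C)OC2)ccc1OCc1ccccc1
F10 | step 5 | 5-[(2R,3S)-1-(benzyloxy)-3-[4-(benzyloxy)-3-methoxyphenyl]-3-{4-methoxy-3-[(triisopropylsilyl)oxy]phenyl}propan-2-yl]-2,2-dimethyl-1,3-dioxane | COc1cc([C@@H](c2cc(O[Si](C(C)C)(C(C)C)C(C)C)c(OC)cc2)[C@@H](COCc2ccccc2)C2COC(C)(C)OC2)ccc1OCc1ccccc1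
F11 | step 13 | benzyl 4-[(1S,2R)-3-hydroxy-1-{4-methoxy-3-[(triisopropylsilyl)oxy]phenyl}-2-(oxetan-3-yl)propyl]-2-methoxyphenyl carbonate | COc1cc([C@@H](c2cc(O[Si](C(C)C)(C(C)C)C(C)C)c(OC)cc2)[C@@H](CO)C2COC2)ccc1OC(=O)OCc1ccccc1
F12 | step 13 | (2R,3S)-3-{4-[(benzyloxycarbonyl)oxy]-3-methoxyphenyl}-3-{4-methoxy-3-[(triisopropylsilyl)oxy]phenyl}-2-(oxetan-3-yl)propyl acetate | COc1cc([C@@H](c2cc(O[Si](C(C)C)(C(C)C)C(C)C)c(OC)cc2)[C@@H](COC(C)=O)C2COC2)ccc1OC(=O)OCc1ccccc1
F13 | step 13 | (2R,3R)-3-{4-[(benzyloxycarbonyl)oxy]-3-methoxyphenyl}-3-(3-hydroxy-4-methoxyphenyl)-2-(oxetan-3-yl)propyl acetate | COc1cc([C@@H](c2cc(O)c(OC)cc2)[C@@H](COC(C)=O)C2COC2)ccc1OC(=O)OCc1ccccc1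
F14 | step 13 | [(1S,2R,3R)-1-{4-[(benzyloxycarbonyl)oxy]-3-methoxyphenyl}-7-hydroxy-3-(hydroxymethyl)-6-methoxy-1,2,3,4-tetrahydronaphthalen-2-yl]methyl acetate | COc1cc([C@H]2c3cc(O)c(OC)cc3C[C@@H](CO)[C@@H]2COC(C)=O)ccc1OC(=O)OCc1ccccc1
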